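**Plan**
- Retrosynthesis: after removal of the silyl and ethyl groups, ring C is cut at O1–C2 and C2–C3 (cyclodehydration, Baker–Venkataraman acyl shift) into a ring A aryl ketone and a ring B benzoic acid. The ketone chain is cut at C4–CH2 (Grignard addition) and C4–C4a (ortho-formylation).
- Ring A is then cut at C8a–C8, C7–C6 and C4a–C8a into 3-ethoxycyclobutenone and a chiral triisopropylsiloxyalkyne.
- Forward: alkyne (steps 1–3), ring A by benzannulation (step 4), acyl chain at C4a (steps 5–7), ring B acid (steps 8–9), ester, acyl shift and ring C closure (steps 10–12), deprotection (steps 13–14).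
- Enabling feature: ring A (C4a, C5, C6, C7, C8, C8a) is a phloroglucinol whose C8 carries the C1'''–C2'''–C3''' chain between O1 (on C8a) and O7. The benzannulation delivers O1 as the only free phenol, O7 as a silyl ether and O5 as an ethyl ether, so the carbonyl can only be placed at C4a and ring C can only close through O1.
- Stereochemistry: the single stereocentre, (S)-C2''', is set in step 1 by catalyst-controlled propargylboration of methacrolein and none of its bonds is broken afterwards.

Key step: step 4

Assumption: the (S)-configured phosphoric acid is taken to direct the allenylboronate to the Si face of methacrolein (mirror image of the Re-face preference of the (R)-acid in allylboration); the configuration of 4 is to be checked by Mosher ester analysis and the antipodal acid used if the sense is opposite.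
Assumption: 3-ethoxycyclobut-2-en-1-one (9) and allenylboronic acid pinacol ester (2) are treated as purchased materials.

**Step 1**
Reactants: 1 methacrolein; 2 allenylboronic acid pinacol ester
Product: 4 (3S)-2-methylhex-1-en-5-yn-3-ol, via borate ester 3 (not isolated)
Conditions: (S)-3,3'-bis(2,4,6-triisopropylphenyl)-1,1'-binaphthyl-2,2'-diyl hydrogen phosphate (5 mol%), 4 Å MS, toluene, −20 °C; aq. NaHCO3
Reagents that add atoms: none
Why: Chiral phosphoric acid catalysed propargylboration, in which the acid hydrogen-bonds to a boronate oxygen and the formyl hydrogen in a closed six-membered chair transition state (SE2' attack through the allene terminus), so that only the homopropargylic alcohol forms and the 3,3'-aryl groups of the catalyst select the Si face of the aldehyde, setting the (S)-carbinol.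

**Step 2**
Reactants: 4 (3S)-2-methylhex-1-en-5-yn-3-ol
Product: 5 tert-butyldimethyl{[(3S)-2-methylhex-1-en-5-yn-3-yl]oxy}silane
Conditions: TBSCl, imidazole, DMF, 0 °C → rt
Reagents that add atoms: tert-butyldimethylsilyl chloride, CC(C)(C)[Si](C)(C)Cl
Why: Imidazole-promoted silylation of a secondary alcohol masks the only O–H before the acetylide chemistry and gives an ether that is inert to the later thermal, organomagnesium and amide-base steps.

**Step 3**
Reactants: 5 tert-butyldimethyl{[(3S)-2-methylhex-1-en-5-yn-3-yl]oxy}silane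
Product: 8 (3S)-3-(tert-butyldimethylsilyloxy)-2-methyl-6-(triisopropylsilyloxy)hex-1-en-5-yne, via lithium acetylide 6 (not isolated), via lithium ynolate 7 (not isolated)
Conditions: LiN(SiMe3)2, THF, −78 °C; LiOOt-Bu (from t-BuOOH and LiN(SiMe3)2, THF, −78 °C), −78 → 0 °C; i-Pr3SiOTf, −78 → 0 °C
Reagents that add atoms: tert-butyl hydroperoxide, CC(C)(C)OO; triisopropylsilyl trifluoromethanesulfonate, CC(C)[Si](C(C)C)(C(C)C)OS(=O)(=O)C(F)(F)F
Why: Acetylide oxidation followed by ynolate O-silylation, in which the lithium acetylide attacks the lithiated oxygen of the peroxide with loss of tert-butoxide and the bulky silyl triflate traps the resulting ynolate on oxygen to give a chromatographically stable triisopropylsiloxyalkyne.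

**Step 4**
Reactants: 8 (3S)-3-(tert-butyldimethylsilyloxy)-2-methyl-6-(triisopropylsilyloxy)hex-1-en-5-yne; 9 3-ethoxycyclobut-2-en-1-one
Product: 14 2-[(2S)-2-(tert-butyldimethylsilyloxy)-3-methylbut-3-en-1-yl]-5-ethoxy-3-(triisopropylsilyloxy)phenol, via ethoxyvinylketene 10 (not isolated), via 4-vinylcyclobutenone adduct 11 (not isolated), via dienylketene 12 (not isolated), via cyclohexadienone 13 (not isolated)
Conditions: 8 (1.0 equiv), 9 (1.2 equiv, added in portions), degassed toluene, 80 → 110 °C, sealed tube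
Reagents that add atoms: none
Why: Danheiser benzannulation: thermal four-electron electrocyclic opening of 9 gives ethoxyvinylketene 10, which adds siloxyalkyne 8 in a [2+2] cycloaddition (forming C8a–C8 and C7–C6) to give 4-vinylcyclobutenone 11, and 11 reopens to dienylketene 12. Ring A then closes by thermal six-electron disrotatory electrocyclisation of 12 (forming C4a–C8a), and cyclohexadienone 13 tautomerises to phenol 14, the aromatisation making the cascade irreversible. The closest known reaction type is the benzannulation of 3-substituted cyclobutenones with trialkylsiloxyalkynes to resorcinol monosilyl ethers; the 3-alkoxy group stays within that class and is expected only to slow the first ring opening through its vinylogous ester character, hence the final heating at 110 °C. The step needs regiocontrol in the [2+2] event, which the ketene-acetal-like polarisation of the siloxyalkyne secures: its chain-bearing carbon is nucleophilic and bonds to the ketene carbonyl carbon (future C8a), while the oxygen-bearing carbon bonds to the ketene α-carbon (future C6), so the chain lands at C8 between the free phenol (O1) and the silyl ether (O7), with the ethoxy group at C5. No stereocentre is created (the ring carbon of 11 that bears the ethoxyvinyl group is transient), and the (S)-carbinol, insulated by the C1''' methylene, the allylic silyl ether and the 1,1-disubstituted alkene should pass through the neutral thermal conditions unchanged.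

**Step 5**
Reactants: 14 2-[(2S)-2-(tert-butyldimethylsilyloxy)-3-methylbut-3-en-1-yl]-5-ethoxy-3-(triisopropylsilyloxy)phenol
Product: 15 6-ethoxy-2-hydroxy-3-[(2S)-2-(tert-butyldimethylsilyloxy)-3-methylbut-3-en-1-yl]-4-(triisopropylsilyloxy)benzaldehyde
Conditions: MgCl2, Et3N, (CH2O)n, THF, reflux; aq. citric acid
Reagents that add atoms: paraformaldehyde (as formaldehyde), C=O
Why: Magnesium-mediated ortho-formylation (Casnati–Skattebøl reaction), in which the magnesium phenoxide delivers formaldehyde through a six-membered chelate to the only free ortho position, C4a, and a second formaldehyde oxidises the benzylic alkoxide by hydride transfer, so C6 is not touched and the silyl ethers survive the mild amine base.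

**Step 6**
Reactants: 15 6-ethoxy-2-hydroxy-3-[(2S)-2-(tert-butyldimethylsilyloxy)-3-methylbut-3-en-1-yl]-4-(triisopropylsilyloxy)benzaldehyde; 16 5-bromo-2-methylpent-2-ene
Product: 18 1-{6-ethoxy-2-hydroxy-3-[(2S)-2-(tert-butyldimethylsilyloxy)-3-methylbut-3-en-1-yl]-4-(triisopropylsilyloxy)phenyl}-5-methylhex-4-en-1-ol (both carbinol epimers), via (4-methylpent-3-enyl)magnesium bromide 17 (not isolated)
Conditions: 16, Mg, THF, rt; then 15 (17 in 2.5 equiv), THF, 0 °C → rt; aq. NH4Cl; crude product used directly
Reagents that add atoms: none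
Why: Grignard addition to a salicylaldehyde, in which the first equivalent forms the magnesium phenoxide and the second adds to the chelated aldehyde, bringing in all carbons of the future C3 prenyl unit, the new carbinol centre being left uncontrolled because the next step oxidises it.

**Step 7**
Reactants: 18 benzylic alcohol from step 6
Product: 19 1-{6-ethoxy-2-hydroxy-3-[(2S)-2-(tert-butyldimethylsilyloxy)-3-methylbut-3-en-1-yl]-4-(triisopropylsilyloxy)phenyl}-5-methylhex-4-en-1-one
Conditions: activated MnO2 (excess), CH2Cl2, rt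
Reagents that add atoms: none
Why: Benzylic alcohol oxidation with MnO2 is selective for the electron-rich benzylic carbinol, leaves the phenol, the alkenes and the silyl ethers alone, and erases the uncontrolled carbinol centre.

**Step 8**
Reactants: 20 2,4-dihydroxybenzaldehyde
Product: 21 2,4-bis(triisopropylsilyloxy)benzaldehyde
Conditions: i-Pr3SiCl, imidazole, DMF, rt → 40 °C
Reagents that add atoms: triisopropylsilyl chloride, CC(C)[Si](Cl)(C(C)C)C(C)C
Why: Imidazole-promoted silylation of both phenols installs bulky triisopropylsilyl groups that should stay on the 2-oxygen through enolate chemistry and mild acid and leave with fluoride at the end.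

**Step 9**
Reactants: 21 2,4-bis(triisopropylsilyloxy)benzaldehyde
Product: 22 2,4-bis(triisopropylsilyloxy)benzoic acid
Conditions: NaClO2, NaH2PO4, 2-methylbut-2-ene, t-BuOH/H2O, rt
Reagents that add atoms: sodium chlorite, [Na+].[O-]Cl=O
Why: Pinnick oxidation converts the aldehyde into the acid under buffered, mildly acidic conditions that aryl silyl ethers tolerate, with 2-methylbut-2-ene scavenging hypochlorous acid before it can chlorinate the electron-rich ring.

**Step 10**
Reactants: 22 2,4-bis(triisopropylsilyloxy)benzoic acid; 19 aryl ketone from step 7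
Product: 24 3-ethoxy-2-(5-methylhex-4-enoyl)-6-[(2S)-2-(tert-butyldimethylsilyloxy)-3-methylbut-3-en-1-yl]-5-(triisopropylsilyloxy)phenyl 2,4-bis(triisopropylsilyloxy)benzoate, via acid chloride 23 (not isolated)
Conditions: 22 (1.3 equiv), (COCl)2, DMF (cat.), CH2Cl2, 0 °C → rt, evaporate; then 19, Et3N, DMAP, CH2Cl2, 0 °C → rt
Reagents that add atoms: none
Why: Acid chloride formation under DMF catalysis followed by DMAP-catalysed O-acylation places the ring B acyl group on O1, the only free hydroxyl in 19, giving the ester needed for the acyl shift.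

**Step 11**
Reactants: 24 aryl ester from step 10
Product: 25 1-[2,4-bis(triisopropylsilyloxy)phenyl]-3-{6-ethoxy-2-hydroxy-3-[(2S)-2-(tert-butyldimethylsilyloxy)-3-methylbut-3-en-1-yl]-4-(triisopropylsilyloxy)phenyl}-2-(3-methylbut-2-en-1-yl)propane-1,3-dione (C2 epimers and enol or hemiketal tautomers)
Conditions: LiN(SiMe3)2 (3 equiv), THF, −78 → 0 °C; AcOH quench; crude product used directly
Reagents that add atoms: none
Why: Baker–Venkataraman rearrangement, in which the lithium enolate of the aryl ketone attacks the neighbouring ester carbonyl through a six-membered transition state and collapse to the phenoxide and the stabilised 1,3-diketonate drives the acyl shift that places the prenyl-bearing carbon between the two carbonyls, the non-nucleophilic amide base leaving the aryl silyl ethers in place.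

**Step 12**
Reactants: 25 1,3-diketone from step 11
Product: 26 2-[2,4-bis(triisopropylsilyloxy)phenyl]-5-ethoxy-8-[(2S)-2-(tert-butyldimethylsilyloxy)-3-methylbut-3-en-1-yl]-3-(3-methylbut-2-en-1-yl)-7-(triisopropylsilyloxy)-4H-chromen-4-one
Conditions: p-TsOH·H2O (10 mol%), toluene, 60 °C
Reagents that add atoms: none
Why: Acid-catalysed cyclodehydration of the o-hydroxyaryl 1,3-diketone closes ring C by 6-exo-trig attack of the C8a hydroxyl, the only free phenol because the 2'-oxygen is silylated, on the ring B carbonyl followed by loss of water, and catalytic acid in an aprotic solvent should spare the silyl ethers and the alkenes.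

**Step 13**
Reactants: 26 protected 5-ethoxyflavone from step 12
Product: 27 2-[2,4-bis(triisopropylsilyloxy)phenyl]-5-hydroxy-8-[(2S)-2-(tert-butyldimethylsilyloxy)-3-methylbut-3-en-1-yl]-3-(3-methylbut-2-en-1-yl)-7-(triisopropylsilyloxy)-4H-chromen-4-one
Conditions: MgI2·OEt2 (4 equiv), toluene, 80 °C; aq. NH4Cl
Reagents that add atoms: none
Why: Chelation-assisted ether cleavage, in which MgI2 binds between the C4 carbonyl and the peri C5 oxygen and iodide displaces the activated ethyl group (SN2) to give the magnesium phenoxide, a mode of cleavage specific to the ether peri to the carbonyl and mild enough for prenyl groups and silyl ethers.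

**Step 14**
Reactants: 27 5-hydroxyflavone tetrasilyl ether from step 13
Product: 28 2-(2,4-dihydroxyphenyl)-5,7-dihydroxy-8-[(2S)-2-hydroxy-3-methylbut-3-en-1-yl]-3-(3-methylbut-2-en-1-yl)-4H-chromen-4-one (CNP0213011.2)
Conditions: Bu4NF, AcOH (1:1, 6 equiv), THF, 0 °C → rt; pH 7 buffer
Reagents that add atoms: none
Why: Fluoride-induced desilylation, driven by Si–F bond formation and buffered with acetic acid, removes the three aryl silyl ethers and the secondary silyl ether under near-neutral conditions, so the prenyl group, the allylic alcohol and the free 2'-hydroxyl are released without acid-promoted cyclisation and the (S)-carbinol is untouched.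

**Compound list**
1 | methacrolein (2-methylprop-2-enal) | C=C(C)C=O | starting material
2 | allenylboronic acid pinacol ester | C=C=CB1OC(C)(C)C(C)(C)O1 | starting material
3 | 4,4,5,5-tetramethyl-2-{[(3S)-2-methylhex-1-en-5-yn-3-yl]oxy}-1,3,2-dioxaborolane | C=C(C)[C@@H](OB1OC(C)(C)C(C)(C)O1)CC#C | intermediate
4 | (3S)-2-methylhex-1-en-5-yn-3-ol | C=C(C)[C@@H](O)CC#C | intermediate
5 | tert-butyldimethyl{[(3S)-2-methylhex-1-en-5-yn-3-yl]oxy}silane | C=C(C)[C@@H](O[Si](C)(C)C(C)(C)C)CC#C | intermediate
6 | lithium acetylide of 5 | C=C(C)[C@@H](O[Si](C)(C)C(C)(C)C)CC#C[Li] | intermediate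
7 | lithium (4S)-4-(tert-butyldimethylsilyloxy)-5-methylhex-5-en-1-yn-1-olate | C=C(C)[C@@H](O[Si](C)(C)C(C)(C)C)CC#CO[Li] | intermediate
8 | (3S)-3-(tert-butyldimethylsilyloxy)-2-methyl-6-(triisopropylsilyloxy)hex-1-en-5-yne | C=C(C)[C@@H](O[Si](C)(C)C(C)(C)C)CC#CO[Si](C(C)C)(C(C)C)C(C)C | intermediate
9 | 3-ethoxycyclobut-2-en-1-one | CCOC1=CC(=O)C1 | starting material
10 | 3-ethoxybuta-1,3-dien-1-one (ethoxyvinylketene) | C=C(OCC)C=C=O | intermediate
11 | 4-(1-ethoxyvinyl)-2-[(2S)-2-(tert-butyldimethylsilyloxy)-3-methylbut-3-en-1-yl]-3-(triisopropylsilyloxy)cyclobut-2-en-1-one (both epimers at ring C4) | C=C(C)[C@@H](O[Si](C)(C)C(C)(C)C)CC1=C(O[Si](C(C)C)(C(C)C)C(C)C)C(C(=C)OCC)C1=O | intermediate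
12 | 5-ethoxy-2-[(2S)-2-(tert-butyldimethylsilyloxy)-3-methylbut-3-en-1-yl]-3-(triisopropylsilyloxy)hexa-1,3,5-trien-1-one (ketene and ethoxyvinyl group cis on the central alkene) | C=C(C)[C@@H](O[Si](C)(C)C(C)(C)C)CC(=C=O)/C(O[Si](C(C)C)(C(C)C)C(C)C)=C\C(=C)OCC | intermediate
13 | 5-ethoxy-2-[(2S)-2-(tert-butyldimethylsilyloxy)-3-methylbut-3-en-1-yl]-3-(triisopropylsilyloxy)cyclohexa-2,4-dien-1-one | C=C(C)[C@@H](O[Si](C)(C)C(C)(C)C)CC1=C(O[Si](C(C)C)(C(C)C)C(C)C)C=C(OCC)CC1=O | intermediate
14 | 2-[(2S)-2-(tert-butyldimethylsilyloxy)-3-methylbut-3-en-1-yl]-5-ethoxy-3-(triisopropylsilyloxy)phenol | C=C(C)[C@@H](O[Si](C)(C)C(C)(C)C)Cc1c(O)cc(OCC)cc1O[Si](C(C)C)(C(C)C)C(C)C | intermediate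
15 | 6-ethoxy-2-hydroxy-3-[(2S)-2-(tert-butyldimethylsilyloxy)-3-methylbut-3-en-1-yl]-4-(triisopropylsilyloxy)benzaldehyde | C=C(C)[C@@H](O[Si](C)(C)C(C)(C)C)Cc1c(O)c(C=O)c(OCC)cc1O[Si](C(C)C)(C(C)C)C(C)C | intermediate
16 | 5-bromo-2-methylpent-2-ene | CC(C)=CCCBr | starting material
17 | (4-methylpent-3-enyl)magnesium bromide | CC(C)=CCC[Mg]Br | intermediate
18 | 1-{6-ethoxy-2-hydroxy-3-[(2S)-2-(tert-butyldimethylsilyloxy)-3-methylbut-3-en-1-yl]-4-(triisopropylsilyloxy)phenyl}-5-methylhex-4-en-1-ol (both carbinol epimers) | C=C(C)[C@@H](O[Si](C)(C)C(C)(C)C)Cc1c(O)c(C(O)CCC=C(C)C)c(OCC)cc1O[Si](C(C)C)(C(C)C)C(C)C | intermediate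
19 | 1-{6-ethoxy-2-hydroxy-3-[(2S)-2-(tert-butyldimethylsilyloxy)-3-methylbut-3-en-1-yl]-4-(triisopropylsilyloxy)phenyl}-5-methylhex-4-en-1-one | C=C(C)[C@@H](O[Si](C)(C)C(C)(C)C)Cc1c(O)c(C(=O)CCC=C(C)C)c(OCC)cc1O[Si](C(C)C)(C(C)C)C(C)C | intermediate
20 | 2,4-dihydroxybenzaldehyde | O=Cc1ccc(O)cc1O | starting material
21 | 2,4-bis(triisopropylsilyloxy)benzaldehyde | O=Cc1ccc(O[Si](C(C)C)(C(C)C)C(C)C)cc1O[Si](C(C)C)(C(C)C)C(C)C | intermediate
22 | 2,4-bis(triisopropylsilyloxy)benzoic acid | O=C(O)c1ccc(O[Si](C(C)C)(C(C)C)C(C)C)cc1O[Si](C(C)C)(C(C)C)C(C)C | intermediate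
23 | 2,4-bis(triisopropylsilyloxy)benzoyl chloride | O=C(Cl)c1ccc(O[Si](C(C)C)(C(C)C)C(C)C)cc1O[Si](C(C)C)(C(C)C)C(C)C | intermediate
24 | 3-ethoxy-2-(5-methylhex-4-enoyl)-6-[(2S)-2-(tert-butyldimethylsilyloxy)-3-methylbut-3-en-1-yl]-5-(triisopropylsilyloxy)phenyl 2,4-bis(triisopropylsilyloxy)benzoate | C=C(C)[C@@H](O[Si](C)(C)C(C)(C)C)Cc1c(OC(=O)c2ccc(O[Si](C(C)C)(C(C)C)C(C)C)cc2O[Si](C(C)C)(C(C)C)C(C)C)c(C(=O)CCC=C(C)C)c(OCC)cc1O[Si](C(C)C)(C(C)C)C(C)C | intermediate
25 | 1-[2,4-bis(triisopropylsilyloxy)phenyl]-3-{6-ethoxy-2-hydroxy-3-[(2S)-2-(tert-butyldimethylsilyloxy)-3-methylbut-3-en-1-yl]-4-(triisopropylsilyloxy)phenyl}-2-(3-methylbut-2-en-1-yl)propane-1,3-dione (C2 epimers) | C=C(C)[C@@H](O[Si](C)(C)C(C)(C)C)Cc1c(O)c(C(=O)C(CC=C(C)C)C(=O)c2ccc(O[Si](C(C)C)(C(C)C)C(C)C)cc2O[Si](C(C)C)(C(C)C)C(C)C)c(OCC)cc1O[Si](C(C)C)(C(C)C)C(C)C | intermediate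
26 | 2-[2,4-bis(triisopropylsilyloxy)phenyl]-5-ethoxy-8-[(2S)-2-(tert-butyldimethylsilyloxy)-3-methylbut-3-en-1-yl]-3-(3-methylbut-2-en-1-yl)-7-(triisopropylsilyloxy)-4H-chromen-4-one | C=C(C)[C@@H](O[Si](C)(C)C(C)(C)C)Cc1c(O[Si](C(C)C)(C(C)C)C(C)C)cc(OCC)c2c(=O)c(CC=C(C)C)c(-c3ccc(O[Si](C(C)C)(C(C)C)C(C)C)cc3O[Si](C(C)C)(C(C)C)C(C)C)oc12 | intermediate
27 | 2-[2,4-bis(triisopropylsilyloxy)phenyl]-5-hydroxy-8-[(2S)-2-(tert-butyldimethylsilyloxy)-3-methylbut-3-en-1-yl]-3-(3-methylbut-2-en-1-yl)-7-(triisopropylsilyloxy)-4H-chromen-4-one | C=C(C)[C@@H](O[Si](C)(C)C(C)(C)C)Cc1c(O[Si](C(C)C)(C(C)C)C(C)C)cc(O)c2c(=O)c(CC=C(C)C)c(-c3ccc(O[Si](C(C)C)(C(C)C)C(C)C)cc3O[Si](C(C)C)(C(C)C)C(C)C)oc12 | intermediate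
28 | 2-(2,4-dihydroxyphenyl)-5,7-dihydroxy-8-[(2S)-2-hydroxy-3-methylbut-3-en-1-yl]-3-(3-methylbut-2-en-1-yl)-4H-chromen-4-one | C=C(C)[C@@H](O)Cc1c(O)cc(O)c2c(=O)c(CC=C(C)C)c(-c3ccc(O)cc3O)oc12 | target

**Step count and risks**
Total step count: 14. Longest linear sequence: 12 steps (steps 1–7 and 10–14); steps 8–9 are the ring B branch.

Steps most likely to fail:

1. Step 4. The push-pull (vinylogous ester) cyclobutenone may open too slowly, so that ketene dimerisation, acylation of the product phenol by the vinylketene, or thermal loss of the siloxyalkyne outruns the cascade. The fallback keeps the same bond construction but makes ketene 10 at room temperature by photochemical Wolff rearrangement. Ethyl vinyl ether is lithiated (t-BuLi, THF, −78 → 0 °C) to (1-ethoxyvinyl)lithium F1, which is acylated with N-methoxy-N-methylacetamide to 3-ethoxybut-3-en-2-one F2. Its lithium enolate (LiN(SiMe3)2, THF, −78 °C) is trifluoroacetylated with 2,2,2-trifluoroethyl trifluoroacetate to 5-ethoxy-1,1,1-trifluorohex-5-ene-2,4-dione F3, and detrifluoroacetylative diazo transfer (MsN3, Et3N, H2O, MeCN) gives 1-diazo-3-ethoxybut-3-en-2-one F4. Irradiation of F4 with alkyne 8 in CH2Cl2 at room temperature generates 10 in the presence of 8, and brief heating in toluene completes the opening and electrocyclisation. The fallback sets out from 8 and returns to the route at phenol 14.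

2. Step 13. Iodide attack at the ethyl carbon is slower than at a methyl group, so the chelate may have to be heated to the point where silyl ethers begin to be lost or the prenyl alkene picks up traces of HI. The fallback changes the mechanism to a Lewis-acid-free nucleophilic dealkylation. From 26, NaSEt (from EtSH and NaH) in DMF at 110 °C should cleave the ethyl ether by SN2 at carbon, the aryloxide leaving group being stabilised by the peri carbonyl. The three aryl silyl ethers are expected to fall off in the same basic medium, so the expected product is 2-(2,4-dihydroxyphenyl)-5,7-dihydroxy-8-[(2S)-2-(tert-butyldimethylsilyloxy)-3-methylbut-3-en-1-yl]-3-(3-methylbut-2-en-1-yl)-4H-chromen-4-one F5. The fluoride conditions of step 14 then remove the remaining secondary silyl ether. The fallback sets out from 26 and returns to the route at target 28.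

3. Step 11. The hindered, α-branched enolate may fail to attack the electron-rich ester carbonyl shielded by the ortho silyloxy group, or silyl migration from the 2'-oxygen to the diketonate may free the 2'-hydroxyl and open the way to ring closure in the wrong direction. The fallback forms the same C–C bond by aldol addition to the more electrophilic aldehyde. The phenoxide–enolate dianion of ketone 19 (LiN(i-Pr)2, 2.2 equiv, THF, −78 °C) adds to aldehyde 21 (in hand from step 8) to give 1-{6-ethoxy-2-hydroxy-3-[(2S)-2-(tert-butyldimethylsilyloxy)-3-methylbut-3-en-1-yl]-4-(triisopropylsilyloxy)phenyl}-2-{[2,4-bis(triisopropylsilyloxy)phenyl](hydroxy)methyl}-5-methylhex-4-en-1-one F6. Oxidation of the crude aldol with Dess–Martin periodinane and NaHCO3 in CH2Cl2 at 0 °C gives the 1,3-diketone. The fallback sets out from 19 and returns to the route at 25.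

**Further compounds**
F1 | step 4 | (1-ethoxyvinyl)lithium | [Li]C(=C)OCC
F2 | step 4 | 3-ethoxybut-3-en-2-one | C=C(OCC)C(C)=O
F3 | step 4 | 5-ethoxy-1,1,1-trifluorohex-5-ene-2,4-dione | C=C(OCC)C(=O)CC(=O)C(F)(F)F
F4 | step 4 | 1-diazo-3-ethoxybut-3-en-2-one | C=C(OCC)C(=O)C=[N+]=[N-]
F5 | step 13 | 2-(2,4-dihydroxyphenyl)-5,7-dihydroxy-8-[(2S)-2-(tert-butyldimethylsilyloxy)-3-methylbut-3-en-1-yl]-3-(3-methylbut-2-en-1-yl)-4H-chromen-4-one | C=C(C)[C@@H](O[Si](C)(C)C(C)(C)C)Cc1c(O)cc(O)c2c(=O)c(CC=C(C)C)c(-c3ccc(O)cc3O)oc12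
F6 | step 11 | 1-{6-ethoxy-2-hydroxy-3-[(2S)-2-(tert-butyldimethylsilyloxy)-3-methylbut-3-en-1-yl]-4-(triisopropylsilyloxy)phenyl}-2-{[2,4-bis(triisopropylsilyloxy)phenyl](hydroxy)methyl}-5-methylhex-4-en-1-one (mixture of aldol diastereomers) | C=C(C)[C@@H](O[Si](C)(C)C(C)(C)C)Cc1c(O)c(C(=O)C(CC=C(C)C)C(O)c2ccc(O[Si](C(C)C)(C(C)C)C(C)C)cc2O[Si](C(C)C)(C(C)C)C(C)C)c(OCC)cc1O[Si](C(C)C)(C(C)C)C(C)C
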